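**Retrosynthetic overview**
1. Last step: the phenol on the C5 aryl ring is released from a pivalate. Ring locants used here are O1, C2 (aryl trans to the C3 methyl), C3, C4, C5 (aryl cis to the C4 methyl); the target is (2S,3S,4S,5R).
2. Key disconnection: the C2–aryl bond, formed from the para C–H of 2,6-dimethoxyphenol and an oxocarbenium ion O1=C2. The ion is made by acid opening of a cyclopropane fused across C2–C3 (a 2-oxabicyclo[3.1.0]hexane), so the cyclopropane CH2 becomes the C3 methyl in the same operation.
3. Enabling feature: C2 is the benzylic carbon of the oxolane ring bonded directly to the ring oxygen O1, so it can be a cation stabilised by O1. Its neighbour C3 carries a methyl that can be stored as a cyclopropane CH2, and the aryl to be attached is a 4-hydroxy-3,5-dimethoxyphenyl ring whose only open, OH-activated position is the attachment carbon.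
4. The cyclopropane comes from a Simmons–Smith reaction on a 2,3-dihydrofuran, anti to the cis C4-methyl/C5-aryl pair. The dihydrofuran comes from cycloisomerisation of a syn homopropargylic alcohol, made from pivaloyl-protected syringaldehyde and an axially chiral allenylstannane derived from but-3-yn-2-ol.
5. Ring order: oxolane ring first (O1–C2 bond, step 5), temporary cyclopropane second (step 6), cyclopropane opened again in the key step; both aromatic rings are bought.

Key step: step 7

Remark: both aryl groups of the target are the same, so the two ring ends are told apart only by configuration; the bond made in the key step is the one at the 2,3-trans end.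

**Route**

Step 1
Reactants: 1 syringaldehyde (4-hydroxy-3,5-dimethoxybenzaldehyde)
Product: 2 4-formyl-2,6-dimethoxyphenyl pivalate
Conditions: PivCl, Et3N, DMAP (cat.), CH2Cl2, 0 °C → rt
Reagents that add atoms: pivaloyl chloride, CC(C)(C)C(=O)Cl
Why: DMAP-catalysed O-acylation of the phenol; the pivalate is chosen because it makes this ring electron-poor (so the later C5 benzylic C–O bond should not ionise in step 7) and should survive BF3, amine, zinc carbenoid and TfOH.

Step 2
Reactants: 3 but-3-yn-2-ol (the enantiomer that leads to 6)
Product: 4 but-3-yn-2-yl methanesulfonate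
Conditions: MsCl, Et3N, CH2Cl2, −78 → 0 °C
Reagents that add atoms: methanesulfonyl chloride, CS(=O)(=O)Cl
Why: O-sulfonylation of the secondary alcohol; no bond at the stereocentre is touched, so the configuration is kept.

Step 3
Reactants: 4 but-3-yn-2-yl methanesulfonate
Product: 5 tributyl(buta-1,2-dien-1-yl)stannane
Conditions: Bu3SnH, LDA, THF, 0 °C; CuBr·SMe2, −78 °C; then 4, −78 °C
Reagents that add atoms: tributyltin hydride (used as Bu3SnLi), CCCC[SnH](CCCC)CCCC
Why: anti-SN2' displacement of the propargylic mesylate by the stannylcuprate should transfer the central chirality of 4 to the allene axis, giving one enantiomer of the allene.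

Step 4
Reactants: 2 4-formyl-2,6-dimethoxyphenyl pivalate; 5 tributyl(buta-1,2-dien-1-yl)stannane (enantiomer chosen for the configuration of 6)
Product: 6 4-[(1R,2S)-1-hydroxy-2-methylbut-3-yn-1-yl]-2,6-dimethoxyphenyl pivalate
Conditions: BF3·OEt2 (1.5 equiv), CH2Cl2, −78 °C; aq. NaHCO3, then aq. KF
Reagents that add atoms: none
Why: SE2' addition of the allenylstannane to the BF3-activated aldehyde through an open transition state (attack anti to tin) should give the syn homopropargylic alcohol; the allene axis sets the methyl-bearing carbon (S) and the open transition state sets the carbinol carbon (R), which become C4 and C5 of the target.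

Step 5
Reactants: 6 4-[(1R,2S)-1-hydroxy-2-methylbut-3-yn-1-yl]-2,6-dimethoxyphenyl pivalate
Product: 7 4-[(2R,3S)-3-methyl-2,3-dihydrofuran-2-yl]-2,6-dimethoxyphenyl pivalate
Conditions: Mo(CO)6 (25 mol%), Et3N, Et2O, hν (350 nm), rt
Reagents that add atoms: none
Why: alkynol cycloisomerisation through a molybdenum vinylidene, in which the hydroxyl adds to the terminal alkyne carbon (endo mode), should give the cyclic enol ether without touching either stereocentre.

Step 6
Reactants: 7 4-[(2R,3S)-3-methyl-2,3-dihydrofuran-2-yl]-2,6-dimethoxyphenyl pivalate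
Product: 8 4-[(1S,3R,4S,5S)-4-methyl-2-oxabicyclo[3.1.0]hexan-3-yl]-2,6-dimethoxyphenyl pivalate
Conditions: Et2Zn (2 equiv), CH2I2 (2 equiv), CH2Cl2, 0 °C; pyridine, then aq. NaHCO3
Reagents that add atoms: diiodomethane, ICI
Why: Simmons–Smith cyclopropanation (Furukawa variant) of the electron-rich enol ether should occur on the face opposite the cis methyl and aryl groups, which fixes both cyclopropane stereocentres and places the future C3 methyl trans to the C4 methyl.

Step 7
Reactants: 8 4-[(1S,3R,4S,5S)-4-methyl-2-oxabicyclo[3.1.0]hexan-3-yl]-2,6-dimethoxyphenyl pivalate; 9 2,6-dimethoxyphenol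
Product: 11 4-[(2R,3S,4S,5S)-5-(4-hydroxy-3,5-dimethoxyphenyl)-3,4-dimethyltetrahydrofuran-2-yl]-2,6-dimethoxyphenyl pivalate, via oxocarbenium ion 10 (not isolated)
Conditions: 9 (3 equiv), TfOH (10 mol%), CH2Cl2/HFIP 4:1, −40 → −10 °C; Et3N quench
Reagents that add atoms: none
Why: Proposed new method: catalytic TfOH should protonate the cyclopropane at its unsubstituted CH2 with push from the O1 lone pair, breaking only the bond between that CH2 and the O-bearing cyclopropane carbon, so that the CH2 becomes the C3 methyl (C3 keeps the configuration fixed in step 6) and the O-bearing carbon becomes C2 of oxocarbenium ion 10, which 2,6-dimethoxyphenol then attacks through its para carbon in a Friedel–Crafts arylation that forms the C2–aryl bond. The closest known reaction types are the acid-catalysed opening of alkoxycyclopropanes to α-methyl oxocarbenium ions (trapped so far by water or alcohols), the TfOH/HFIP ring-opening hydroarylation of cyclopropanes, and the Lewis-acid Friedel–Crafts arylation of 2-alkoxytetrahydrofurans by phenols. No ring is closed: the temporary three-membered ring is opened and the oxolane ring is kept. The one new stereocentre, C2, should be set by attack of the arene on the face of 10 anti to the adjacent C3 methyl (1,2-induction, giving 2,3-trans), and because the new C2–O1 bond is a p-hydroxybenzylic ether that can re-ionise under the acid, any 2,3-cis isomer should drain to the more stable trans isomer. Three selectivities are needed: cleavage of the exocyclic cyclopropane bond and not the ring-fusion bond (secured because the proton goes to the least substituted carbon and the cation forms next to oxygen), para attack on the arene (secured by the free OH as strongest donor with both ortho positions blocked by OMe), and integrity of C5 (secured by the electron-withdrawing pivalate, which keeps the C5–O1 bond from ionising).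

Step 8
Reactants: 11 4-[(2R,3S,4S,5S)-5-(4-hydroxy-3,5-dimethoxyphenyl)-3,4-dimethyltetrahydrofuran-2-yl]-2,6-dimethoxyphenyl pivalate
Product: 12 4,4'-[(2S,3S,4S,5R)-3,4-dimethyltetrahydrofuran-2,5-diyl]bis(2,6-dimethoxyphenol) (target)
Conditions: NaOMe (3 equiv), MeOH/THF, 40 °C, Ar; AcOH quench
Reagents that add atoms: none
Why: transesterification of the aryl pivalate by methoxide should release the second phenol; the oxolane and its four stereocentres are stable to base, and air is excluded to protect the electron-rich phenols.

**Compound list**
1 | syringaldehyde (4-hydroxy-3,5-dimethoxybenzaldehyde) | COc1cc(C=O)cc(OC)c1O | starting material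
2 | 4-formyl-2,6-dimethoxyphenyl pivalate | COc1cc(C=O)cc(OC)c1OC(=O)C(C)(C)C | intermediate
3 | but-3-yn-2-ol (one enantiomer; stereochemistry of 3, 4 and 5 not shown) | CC(O)C#C | starting material
4 | but-3-yn-2-yl methanesulfonate | CC(OS(C)(=O)=O)C#C | intermediate
5 | tributyl(buta-1,2-dien-1-yl)stannane | CCCC[Sn](CCCC)(CCCC)C([H])=C=C([H])C | intermediate
6 | 4-[(1R,2S)-1-hydroxy-2-methylbut-3-yn-1-yl]-2,6-dimethoxyphenyl pivalate | COc1cc([C@H](O)[C@@H](C)C#C)cc(OC)c1OC(=O)C(C)(C)C | intermediate
7 | 4-[(2R,3S)-3-methyl-2,3-dihydrofuran-2-yl]-2,6-dimethoxyphenyl pivalate | COc1cc([C@@H]2OC=C[C@@H]2C)cc(OC)c1OC(=O)C(C)(C)C | intermediate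
8 | 4-[(1S,3R,4S,5S)-4-methyl-2-oxabicyclo[3.1.0]hexan-3-yl]-2,6-dimethoxyphenyl pivalate | COc1cc([C@@H]2O[C@H]3C[C@H]3[C@@H]2C)cc(OC)c1OC(=O)C(C)(C)C | intermediate
9 | 2,6-dimethoxyphenol | COc1cccc(OC)c1O | starting material
10 | (2R,3S,4S)-2-(3,5-dimethoxy-4-pivaloyloxyphenyl)-3,4-dimethyl-3,4-dihydro-2H-furan-1-ium (oxocarbenium ion, triflate counter-ion) | COc1cc([C@@H]2[O+]=C[C@@H](C)[C@@H]2C)cc(OC)c1OC(=O)C(C)(C)C | intermediate (not isolated)
11 | 4-[(2R,3S,4S,5S)-5-(4-hydroxy-3,5-dimethoxyphenyl)-3,4-dimethyltetrahydrofuran-2-yl]-2,6-dimethoxyphenyl pivalate | COc1cc([C@H]2O[C@@H](c3cc(OC)c(OC(=O)C(C)(C)C)c(OC)c3)[C@@H](C)[C@@H]2C)cc(OC)c1O | intermediate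
12 | 4,4'-[(2S,3S,4S,5R)-3,4-dimethyltetrahydrofuran-2,5-diyl]bis(2,6-dimethoxyphenol) | COc1cc([C@H]2O[C@@H](c3cc(OC)c(O)c(OC)c3)[C@@H](C)[C@@H]2C)cc(OC)c1O | target

**Count**
Total step count: 8. Longest linear sequence: 7 steps (3 → 4 → 5 → 6 → 7 → 8 → 11 → 12; steps 2 to 8).

**Steps most likely to fail, with fallbacks**

Step 7 (Proposed new method). The three events may not mesh in one flask. The cation may lose the C3 proton faster than it is arylated, which would scramble C3 through the enol ether. The product may also re-ionise at C2 and take up a second arene, and ring opening may be slow at the low temperature that the arylation needs. The fallback uses known chemistry and separates ring opening from arylation. It sets out from 8, which is opened by acid-catalysed methanolysis (TsOH cat., MeOH, rt; the classical alkoxycyclopropane to α-methyl acetal opening, in which the cation is trapped at once by solvent). This should give the methyl acetal 4-[(2R,3S,4S)-5-methoxy-3,4-dimethyltetrahydrofuran-2-yl]-2,6-dimethoxyphenyl pivalate F1 as an anomer mixture. After isolation, F1 is subjected to the established Friedel–Crafts arylation of a 2-methoxytetrahydrofuran with 9 (BF3·OEt2, CH2Cl2, −78 → −40 °C), which returns to the route at 11.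

Step 4. The open transition state may give poor syn/anti discrimination with an aromatic aldehyde, and the stannane may lose some axial purity on handling. The fallback makes the anti isomer through a closed transition state and then inverts the carbinol. It sets out from 2. Commercial but-3-yn-2-ol (the enantiomer that furnishes F4) is mesylated to but-3-yn-2-yl methanesulfonate F2. Treatment of F2 with Pd(OAc)2/PPh3 (cat.) and Et2Zn in THF at −20 °C should form buta-1,2-dien-1-yl(ethyl)zinc F3 in the flask. F3 should add to 2 through a six-membered transition state to give the anti alcohol 4-[(1S,2S)-1-hydroxy-2-methylbut-3-yn-1-yl]-2,6-dimethoxyphenyl pivalate F4. Mitsunobu inversion of the benzylic carbinol (4-nitrobenzoic acid, PPh3, DIAD, THF, 0 °C) should give (1R,2S)-1-(3,5-dimethoxy-4-pivaloyloxyphenyl)-2-methylbut-3-yn-1-yl 4-nitrobenzoate F5. Brief methanolysis (K2CO3, MeOH, 0 °C; the activated nitrobenzoate should cleave much faster than the hindered aryl pivalate) returns to the route at 6.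

Step 5. The vinylidene catalyst may stall with a propargylic methyl next to the alkyne, and the enol ether may hydrolyse or oligomerise during the long irradiation. The fallback uses π-acid activation of the alkyne and goes through an acetal. It sets out from 6. Gold-catalysed tandem cycloisomerisation and methanol addition (Ph3PAuCl/AgOTf cat., TsOH cat., MeOH, rt) should give 4-[(2R,3S)-5-methoxy-3-methyltetrahydrofuran-2-yl]-2,6-dimethoxyphenyl pivalate F6. Elimination of methanol from the acetal (TMSOTf, iPr2NEt, CH2Cl2, 0 °C → rt) returns to the route at 7.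

**Further compounds**
F1 | step 7 | 4-[(2R,3S,4S)-5-methoxy-3,4-dimethyltetrahydrofuran-2-yl]-2,6-dimethoxyphenyl pivalate (anomer mixture) | COc1cc([C@@H]2OC(OC)[C@@H](C)[C@@H]2C)cc(OC)c1OC(=O)C(C)(C)C
F2 | step 4 | but-3-yn-2-yl methanesulfonate (mirror image of 4; stereochemistry of F2 and F3 not shown) | CC(OS(C)(=O)=O)C#C
F3 | step 4 | buta-1,2-dien-1-yl(ethyl)zinc (formed in the flask) | CC[Zn]C([H])=C=C([H])C
F4 | step 4 | 4-[(1S,2S)-1-hydroxy-2-methylbut-3-yn-1-yl]-2,6-dimethoxyphenyl pivalate | COc1cc([C@@H](O)[C@@H](C)C#C)cc(OC)c1OC(=O)C(C)(C)C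
F5 | step 4 | (1R,2S)-1-(3,5-dimethoxy-4-pivaloyloxyphenyl)-2-methylbut-3-yn-1-yl 4-nitrobenzoate | COc1cc([C@H](OC(=O)c2ccc(cc2)[N+](=O)[O-])[C@@H](C)C#C)cc(OC)c1OC(=O)C(C)(C)C
F6 | step 5 | 4-[(2R,3S)-5-methoxy-3-methyltetrahydrofuran-2-yl]-2,6-dimethoxyphenyl pivalate (anomer mixture) | COc1cc([C@@H]2OC(OC)C[C@@H]2C)cc(OC)c1OC(=O)C(C)(C)C
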